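Its constants belong to no real substance; no experiment stands behind them.

The vessel is a closed, stirred, isothermal flask in which starting material splits between target and intermediate A, while protic impurity and capture agent each take their share.

starting material 20 mM; capture agent 20.0 mM; protic impurity 1.00 mM; time 30 min

    starting material → target (k1 = 0.26 s⁻¹)
    starting material → intermediate A (k2 = 0.23 s⁻¹)
    intermediate A → intermediate B (k3 = 0.054 s⁻¹)
    intermediate B → side product (k4 = 0.19 s⁻¹)
    intermediate B ⇌ intermediate C (K5 = 0.53, k5 = 0.25 s⁻¹)
    crystals ⇌ target, rate k6*(cs6 - [target]) while solid is left; crystals form when [target] > cs6 (cs6 = 0.22 mM, k6 = 1.9 s⁻¹)
    capture agent + intermediate B → trapped intermediate (k7 = 8.7 L mol⁻¹ s⁻¹)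
    starting material + protic impurity → quenched substrate (k8 = 1200 L mol⁻¹ s⁻¹)

- amounts and yields of target count crystals too
- given per volume of solution although it is solid: crystals
- the reaction counts as stopped when no species that holds the starting material changes by six tenths of a point or more over the second half of the time
- run time (flask): 30 min

* which holds at 30 min: what has brought the reaction to rest, or that it has not come to rest (all of the starting material has reacted / it is still moving / forward and back rates have come level)
* amount of target at 30 min, in percent of the starting material charged
* amount of side product at 30 min, in percent of the starting material charged
* amount of trapped intermediate at 30 min, in percent of the starting material charged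

Two numbers here seem not to go together. The capture agent is charged at 20.0 mM, level with the starting material, and its constant with intermediate B reads 8.7 L mol⁻¹ s⁻¹ against 0.19 s⁻¹ for the loss to side product. Yet I expect about half of intermediate B to escape capture.

The two constants have different units, so I turn them into times at the charged amounts. Capture is then pseudo-first-order, with a half-life of 3.98 s, and the loss to side product has a half-life of 3.65 s, so the two run nearly level. The quantity I carry is the capture ratio, the rate of capture over the rate of loss to side product, a selectivity factor. At the charge it is 0.916. Since [intermediate B] stands in both rates, it drops out of the ratio, which falls as [capture agent] falls.

First the feed. The impurity has a half-life of 0.0289 s at the charged starting material, whose own half-life by its two first-order steps is 1.41 s, so I take 1.00 mM of starting material as quenched. The rest splits by its two first-order steps, giving target 50.4% and 8.92 mM of intermediate A. At the charged ratio, 4.26 mM would be trapped. Taking the capture agent at its charge less half of that amount gives a mean ratio of 0.818, and a second pass gives 4.01 mM. So I commit to trapped intermediate 20.1% and side product 24.5%. Intermediate A has a half-life of 12.8 s, far inside 30 min, so I expect the flask to be at rest.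

The forecast says all of the starting material has reacted, with target 50.4%, side product 24.5% and trapped intermediate 20.1%, the same figures as mine. Its ground for the last two is “All 8.92 mM ends as side product or trapped intermediate”.

In the flask, all of the starting material has reacted, with target 50.4%, side product 24.5% and trapped intermediate 20.1%. In this flask 80% of the capture agent is left at 30.0 min, so the mean of the capture ratio at the charge and at that moment is 0.824, and the quotient of trapped intermediate over side product is 0.820. In the neighbour flask with 34 mM of capture agent the ratio starts at 1.56, a first pass gives 5.43 mM trapped, the mean becomes 1.43, and I reckon 26.3% trapped. That neighbour flask ends with 26.3% trapped intermediate and 18.3% side product.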